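All runs are simulated from invented constants.

Count the second reagent.

| flask | substrate | partner | solid second reagent | remark | time |
|---|---|---|---|---|---|
| Sunday's | 0.050 M | 0.60 equiv | 1.3 equiv | run made earlier |  |
| Tuesday's | 0.050 M | 0.30 equiv | 1.3 equiv | run made earlier |  |
| summer | 0.050 M | 0.600 equiv | 1.30 equiv | everything together at the start | 80 min |
| autumn | 0.050 M (fed, over 30 min) | 0.600 equiv | 1.30 equiv | all else is in the flask from the start; the feed brings no volume worth counting | 80 min |
| dawn | 0.050 M | 0.600 equiv (fed, over 30 min) | 1.30 equiv | all else is in the flask from the start; the feed brings no volume worth counting | 80 min |

| run | time / min | side product B / % | target / % |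
|---|---|---|---|
| Sunday's | 4.00 | 15 | 19 |
| Sunday's | 6.00 | 16 | 30 |
| Sunday's | 8.00 | 17 | 33 |
| Sunday's | 15.0 | 23 | 37 |
| Sunday's | 20.0 | 24 | 41 |
| Sunday's | 30.0 | 26 | 41 |
| Sunday's | 50.0 | 27 | 42 |
| Tuesday's | 3.00 | 11 | 8 |
| Tuesday's | 6.00 | 12 | 16 |
| Tuesday's | 10.0 | 13 | 17 |
| Tuesday's | 15.0 | 16 | 18 |
| Tuesday's | 20.0 | 21 | 17 |
| Tuesday's | 25.0 | 18 | 20 |

(readings scatter by 2 percentage points)

- percentages count the substrate that a species holds: one side product B counts as two
- solid, in amounts per volume of the solution: solid second reagent
- reactions considered so far: substrate + partner -> intermediate; second reagent + intermediate -> target; substrate + second reagent -> side product A; solid second reagent <-> second reagent; substrate + intermediate -> side product B; 2 second reagent -> homo dimer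
- at the start none of the solid second reagent is in solution

1. the flask that comes out highest in amount of side product B, in percent of the substrate charged; "all alike" if 1.5 percentage points covers them all (summer / autumn / dawn / all alike)
2. amount of side product B at the end, in percent of the substrate charged, summer
3. amount of side product B at the end, in percent of the substrate charged, autumn
4. amount of side product B at the end, in percent of the substrate charged, dawn

1. By the listed reactions, each substrate in target or side product A has taken one second reagent, and substrate in side product B has taken none. I call substrate outside target and side product A uncarried: it stands as side product B, intermediate or unreacted substrate.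

2. I take Sunday's run as finished at 50.0 min, read side product B there as 27%, and assume the rest of its substrate stands as target or side product A. That gives 0.438 as the self-loss share: the part of the charged reagent that reaches neither target nor side product A. The uncarried part is then one minus the charge times what the share leaves.

3. The extremes are easy. At share zero, 1.30 equiv covers the substrate and nothing need stay uncarried. At share one, no substrate is carried.

4. Summer has Sunday's charges, so I expect side product B near Sunday's reading. In autumn the substrate takes 30 min to enter, longer than Sunday's first reading, when side product B already stood at 15%. Dissolved reagent therefore meets less substrate, and I put the share midway between Sunday's and one. That leaves 63.5% uncarried, so I rank autumn highest, with side product B somewhat below that figure. In dawn some uncarried substrate may stand as intermediate, so I expect side product B below summer's.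

5. The forecast differs from me on autumn. It names summer, with 27.5% for summer, 8% for autumn and 14% for dawn, reasoning that “Autumn keeps substrate low while dissolved reagent is already present”.

6. The flasks give 27.2% for summer, 48.2% for autumn and 19.0% for dawn, so autumn is highest.

    substrate + partner → intermediate (k = 18.0 L mol⁻¹ min⁻¹)
    second reagent + intermediate → target (k = 11.0 L mol⁻¹ min⁻¹)
    substrate + second reagent → side product A (k = 3.50 L mol⁻¹ min⁻¹)
    solid second reagent ⇌ second reagent, rate k4*(cs4 - [second reagent]) while solid is left; crystals form when [second reagent] > cs4 (solubility = 20.0 mM, k = 6.30 min⁻¹)
    substrate + intermediate → side product B (k = 2.90 L mol⁻¹ min⁻¹)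
    2 second reagent → homo dimer (k = 5.40 L mol⁻¹ min⁻¹)

7. In autumn the homo dimer holds 0.0239 M at 80.0 min, a self-loss share of 0.735, above the share I read from Sunday's run, and 0.0056% of the charged second reagent is still there, solid or dissolved. With dissolved reagent held at its solubility of 20 mM, the homo dimer step by itself uses a quantity equal to the charge in 15.0 min, shorter than autumn's feed. For dawn with 0.780 equiv of solid second reagent, Sunday's share gives 56.2% uncarried. That flask ends with 31.6% side product B and 26.9% intermediate, together 58.5%.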